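The oxepine ring is disconnected at the O1–C7 ether bond together with the bond from C6 to the side chain. The ring atoms C5=C6–C7H2–O1 are treated as a masked terminal allene. The precursor is an acyclic γ-allenol, a tert-butyl (S)-2-hydroxy-2-(aroylmethyl)hepta-5,6-dienoate, which already carries the quaternary carbinol C2 from a copper–bis(oxazoline) Mukaiyama aldol between an allenyl α-ketoester and an aryl enolsilane. In the key step divalent palladium triggers 7-endo attack of the tertiary hydroxyl on the terminal allene carbon, closing the tetrahydrooxepine through O1–C7. The resulting C6 vinylpalladium adds to acrolein, installing the side-chain aldehyde in the same operation. Wittig olefination, deprotection and aldehyde reduction complete the route.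

Key step: step 7

Remark: oxepine numbering O1, C2 (quaternary, S), C3, C4, C5=C6, C7H2 is used throughout; the (S,S)-tert-butyl-bis(oxazoline) copper catalyst is assumed to give the (S)-carbinol by si-face attack, as in the square-planar chelate model for pyruvate esters.

Step 1
Reactants: 1 but-3-yn-1-ol
Product: 3 penta-3,4-dien-1-ol, via propargylic amine 2 (not isolated)
Conditions: (CH2O)n, CuI (0.5 equiv), iPr2NH, 1,4-dioxane, reflux
Reagents that add atoms: paraformaldehyde (formaldehyde), C=O
Why: Crabbé allene homologation, in which the CuI-mediated Mannich reaction gives propargylic amine 2, which then transfers a hydride from an isopropyl C–H and loses the imine to leave the terminal allene, the free hydroxyl being tolerated.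

Step 2
Reactants: 3 penta-3,4-dien-1-ol
Product: 4 5-bromopenta-1,2-diene
Conditions: CBr4, PPh3, CH2Cl2, 0 °C
Reagents that add atoms: carbon tetrabromide, BrC(Br)(Br)Br
Why: Appel bromination of the primary alcohol proceeds by SN2 displacement of the oxyphosphonium group under neutral conditions that leave the allene untouched.

Step 3
Reactants: 4 5-bromopenta-1,2-diene; 5 di-tert-butyl oxalate
Product: 7 tert-butyl 2-oxohepta-5,6-dienoate, via Grignard reagent 6 (not isolated)
Conditions: Mg, THF, 0 °C → rt; then addition to 5 (1.5 equiv), THF, −78 °C; 1 M HCl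
Reagents that add atoms: none
Why: Grignard formation followed by mono-acylation with excess di-tert-butyl oxalate at −78 °C, where the magnesium hemiketal alkoxide persists until the acidic quench and the bulky tert-butyl ester suppresses a second addition, should give the α-ketoester.

Step 4
Reactants: 8 1-(2,5-dihydroxyphenyl)ethan-1-one
Product: 9 1-[2,5-bis(methoxymethoxy)phenyl]ethan-1-one
Conditions: MOMCl (3 equiv), iPr2NEt (4 equiv), CH2Cl2, 0 → 40 °C
Reagents that add atoms: chloromethyl methyl ether (MOMCl), COCCl
Why: O-alkylation of both phenols with the reactive α-chloro ether (acetal protection), with gentle warming to engage the hydrogen-bonded ortho hydroxyl, masks the hydroquinone against base, Lewis acid and palladium in the later steps.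

Step 5
Reactants: 9 1-[2,5-bis(methoxymethoxy)phenyl]ethan-1-one
Product: 11 {[1-(2,5-bis(methoxymethoxy)phenyl)ethenyl]oxy}trimethylsilane, via lithium enolate 10 (not isolated)
Conditions: LiN(SiMe3)2, THF, −78 °C; then Me3SiCl, −78 → 0 °C; non-aqueous work-up
Reagents that add atoms: chlorotrimethylsilane, C[Si](C)(C)Cl
Why: Kinetic deprotonation of the methyl ketone and O-silylation of the lithium enolate (enol silane formation) avoids the Lewis-acidic silyl triflate conditions that could cleave the MOM ethers.

Step 6
Reactants: 7 tert-butyl 2-oxohepta-5,6-dienoate; 11 {[1-(2,5-bis(methoxymethoxy)phenyl)ethenyl]oxy}trimethylsilane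
Product: 13 tert-butyl (2S)-2-{2-[2,5-bis(methoxymethoxy)phenyl]-2-oxoethyl}-2-hydroxyhepta-5,6-dienoate, via silyl aldol 12 (not isolated)
Conditions: [Cu((S,S)-tBu-box)](OTf)2 (10 mol %; ligand 2,2′-(propane-2,2-diyl)bis[(4S)-4-tert-butyl-4,5-dihydrooxazole]), THF, −78 → −40 °C; then 1 M HCl, THF, 0 °C
Reagents that add atoms: none
Why: Copper–bis(oxazoline)-catalysed enantioselective Mukaiyama aldol, in which α-ketoester 7 chelates the square-planar divalent copper centre through both carbonyls, the tert-butyl group of the (S,S)-ligand shields the re face and enolsilane 11 adds to the si face to set C2 as (S), after which dilute acid cleaves the tertiary silyl ether 12 without touching the aryl MOM ethers.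

Step 7
Reactants: 13 tert-butyl (2S)-2-{2-[2,5-bis(methoxymethoxy)phenyl]-2-oxoethyl}-2-hydroxyhepta-5,6-dienoate; 14 acrolein (prop-2-enal)
Product: 16 tert-butyl (2S)-2-{2-[2,5-bis(methoxymethoxy)phenyl]-2-oxoethyl}-6-(3-oxopropyl)-2,3,4,7-tetrahydrooxepine-2-carboxylate, via vinylpalladium bromide 15 (not isolated)
Conditions: PdCl2(MeCN)2 (10 mol %), LiBr (4 equiv), acrolein (5 equiv), THF, 0 °C → rt
Reagents that add atoms: none
Why: Proposed new method: divalent palladium coordinates the distal C6=C7 π-bond of the allene on the face away from the tether, the tertiary hydroxyl attacks the unsubstituted terminus C7 (anti-oxypalladation) to give the C6 σ-vinylpalladium 15, this inserts acrolein at its CH2 terminus and the palladium enolate is protonated by the HBr released on ring closure, so the divalent palladium catalyst is regenerated without an oxidant. The closest known reaction types are the PdCl2-catalysed cyclisative coupling of γ-allenols with allyl bromide, which closes 2,3,4,7-tetrahydrooxepines in the same sense, and the bromide-promoted nucleopalladation of allenes and alkynes terminated by conjugate addition to acrolein. The one ring formed is closed in the 7-endo mode at the terminal allene carbon, through O1–C7. No stereocentre is created: C2 is untouched and the C5=C6 bond can only be cis inside the seven-membered ring. The step needs 7-endo closure in preference to 5-exo attack at C5, which the unhindered CH2 terminus, the preference of divalent palladium for the less substituted π-bond and the gem-disubstituted carbinol (Thorpe–Ingold effect) should favour. It also needs protonolysis in preference to β-hydride elimination, which excess bromide should secure by occupying the vacant coordination site on palladium.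

Step 8
Reactants: 16 tert-butyl (2S)-2-{2-[2,5-bis(methoxymethoxy)phenyl]-2-oxoethyl}-6-(3-oxopropyl)-2,3,4,7-tetrahydrooxepine-2-carboxylate; 17 2-(triphenylphosphoranylidene)propanal
Product: 18 tert-butyl (2S)-2-{2-[2,5-bis(methoxymethoxy)phenyl]-2-oxoethyl}-6-[(3E)-4-methyl-5-oxopent-3-en-1-yl]-2,3,4,7-tetrahydrooxepine-2-carboxylate
Conditions: 17 (1.5 equiv), toluene, 80 °C
Reagents that add atoms: none
Why: Wittig olefination with the stabilised formyl ylide should react only with the aliphatic aldehyde (not the aryl ketone or ester) and, under thermodynamic control of the oxaphosphetane, give the (E)-trisubstituted enal.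

Step 9
Reactants: 18 tert-butyl (2S)-2-{2-[2,5-bis(methoxymethoxy)phenyl]-2-oxoethyl}-6-[(3E)-4-methyl-5-oxopent-3-en-1-yl]-2,3,4,7-tetrahydrooxepine-2-carboxylate
Product: 19 (2S)-2-[2-(2,5-dihydroxyphenyl)-2-oxoethyl]-6-[(3E)-4-methyl-5-oxopent-3-en-1-yl]-2,3,4,7-tetrahydrooxepine-2-carboxylic acid
Conditions: CF3CO2H/CH2Cl2/H2O (20:75:5), 0 °C → rt
Reagents that add atoms: none
Why: Acidolysis cleaves the tert-butyl ester through the tert-butyl cation and hydrolyses both aryl MOM acetals, while the enal, the ring alkene and the allylic ether of the oxepine, none of which gives a well-stabilised cation, should survive dilute acid at or below room temperature.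

Step 10
Reactants: 19 (2S)-2-[2-(2,5-dihydroxyphenyl)-2-oxoethyl]-6-[(3E)-4-methyl-5-oxopent-3-en-1-yl]-2,3,4,7-tetrahydrooxepine-2-carboxylic acid
Product: 20 (2S)-2-[2-(2,5-dihydroxyphenyl)-2-oxoethyl]-6-[(3E)-5-hydroxy-4-methylpent-3-en-1-yl]-2,3,4,7-tetrahydrooxepine-2-carboxylic acid
Conditions: NaBH4 (2 equiv), MeOH/THF, −40 °C, argon; then pH 3 phosphate buffer
Reagents that add atoms: none
Why: Chemoselective 1,2-reduction of the aldehyde by borohydride at low temperature should leave the hindered, hydrogen-bonded 2-hydroxyaryl ketone and the carboxylate untouched, so that only the (E)-allylic alcohol forms and C2 is not affected.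

Compound list
1 | but-3-yn-1-ol | C#CCCO | starting material
2 | 5-(diisopropylamino)pent-3-yn-1-ol (propargylic amine, not isolated) | CC(C)N(CC#CCCO)C(C)C | intermediate
3 | penta-3,4-dien-1-ol | C=C=CCCO | intermediate
4 | 5-bromopenta-1,2-diene | C=C=CCCBr | intermediate
5 | di-tert-butyl oxalate | CC(C)(C)OC(=O)C(=O)OC(C)(C)C | starting material
6 | penta-3,4-dien-1-ylmagnesium bromide (Grignard reagent, not isolated) | C=C=CCC[Mg]Br | intermediate
7 | tert-butyl 2-oxohepta-5,6-dienoate | C=C=CCCC(=O)C(=O)OC(C)(C)C | intermediate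
8 | 1-(2,5-dihydroxyphenyl)ethan-1-one | CC(=O)c1cc(O)ccc1O | starting material
9 | 1-[2,5-bis(methoxymethoxy)phenyl]ethan-1-one | CC(=O)c1cc(OCOC)ccc1OCOC | intermediate
10 | lithium 1-[2,5-bis(methoxymethoxy)phenyl]ethen-1-olate (lithium enolate, not isolated) | [Li]OC(=C)c1cc(OCOC)ccc1OCOC | intermediate
11 | {[1-(2,5-bis(methoxymethoxy)phenyl)ethenyl]oxy}trimethylsilane | C=C(O[Si](C)(C)C)c1cc(OCOC)ccc1OCOC | intermediate
12 | tert-butyl (2S)-2-{2-[2,5-bis(methoxymethoxy)phenyl]-2-oxoethyl}-2-[(trimethylsilyl)oxy]hepta-5,6-dienoate (silyl aldol, not isolated) | C=C=CCC[C@](O[Si](C)(C)C)(CC(=O)c1cc(OCOC)ccc1OCOC)C(=O)OC(C)(C)C | intermediate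
13 | tert-butyl (2S)-2-{2-[2,5-bis(methoxymethoxy)phenyl]-2-oxoethyl}-2-hydroxyhepta-5,6-dienoate | C=C=CCC[C@](O)(CC(=O)c1cc(OCOC)ccc1OCOC)C(=O)OC(C)(C)C | intermediate
14 | acrolein (prop-2-enal) | C=CC=O | starting material
15 | tert-butyl (2S)-2-{2-[2,5-bis(methoxymethoxy)phenyl]-2-oxoethyl}-6-(bromopalladio)-2,3,4,7-tetrahydrooxepine-2-carboxylate (C6 vinylpalladium bromide, further ligands omitted, not isolated) | Br[Pd]C1=CCC[C@](CC(=O)c2cc(OCOC)ccc2OCOC)(C(=O)OC(C)(C)C)OC1 | intermediate
16 | tert-butyl (2S)-2-{2-[2,5-bis(methoxymethoxy)phenyl]-2-oxoethyl}-6-(3-oxopropyl)-2,3,4,7-tetrahydrooxepine-2-carboxylate | O=CCCC1=CCC[C@](CC(=O)c2cc(OCOC)ccc2OCOC)(C(=O)OC(C)(C)C)OC1 | intermediate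
17 | 2-(triphenylphosphoranylidene)propanal | CC(C=O)=P(c1ccccc1)(c1ccccc1)c1ccccc1 | starting material
18 | tert-butyl (2S)-2-{2-[2,5-bis(methoxymethoxy)phenyl]-2-oxoethyl}-6-[(3E)-4-methyl-5-oxopent-3-en-1-yl]-2,3,4,7-tetrahydrooxepine-2-carboxylate | C/C(=C\CCC1=CCC[C@](CC(=O)c2cc(OCOC)ccc2OCOC)(C(=O)OC(C)(C)C)OC1)C=O | intermediate
19 | (2S)-2-[2-(2,5-dihydroxyphenyl)-2-oxoethyl]-6-[(3E)-4-methyl-5-oxopent-3-en-1-yl]-2,3,4,7-tetrahydrooxepine-2-carboxylic acid | C/C(=C\CCC1=CCC[C@](CC(=O)c2cc(O)ccc2O)(C(=O)O)OC1)C=O | intermediate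
20 | (2S)-2-[2-(2,5-dihydroxyphenyl)-2-oxoethyl]-6-[(3E)-5-hydroxy-4-methylpent-3-en-1-yl]-2,3,4,7-tetrahydrooxepine-2-carboxylic acid | C/C(=C\CCC1=CCC[C@](CC(=O)c2cc(O)ccc2O)(C(=O)O)OC1)CO | target

Total step count: 10. Longest linear sequence: 8 steps (steps 1, 2, 3, 6, 7, 8, 9, 10 from but-3-yn-1-ol); steps 4 and 5 form the second branch, which joins at step 6.

Steps most likely to fail

Step 7. The hydroxyl may close onto the inner allene carbon C5 (5-exo closure to a 2-alkenyl tetrahydrofuran). Alternatively, the vinylpalladium species may not be intercepted by acrolein: protodepalladation would give simple hydroalkoxylation, and β-hydride elimination after insertion would reduce the catalyst to zerovalent palladium and stop turnover. The fallback sets out from 13 and uses the known cyclisative coupling of γ-allenols with allyl bromide, in which C–C bond formation ends by β-bromide elimination and so regenerates divalent palladium directly. Treatment of 13 with PdCl2 (5 mol %) and allyl bromide (5 equiv) in DMF at room temperature should give tert-butyl (2S)-2-{2-[2,5-bis(methoxymethoxy)phenyl]-2-oxoethyl}-6-(prop-2-en-1-yl)-2,3,4,7-tetrahydrooxepine-2-carboxylate F1. Hydroboration of the terminal vinyl group with 9-BBN (THF, 0 °C → rt) should be selective over the trisubstituted ring alkene and the hindered aryl ketone and give the B-alkyl-9-borabicyclo[3.3.1]nonane adduct F2. Oxidation with NaBO3·4H2O should give tert-butyl (2S)-2-{2-[2,5-bis(methoxymethoxy)phenyl]-2-oxoethyl}-6-(3-hydroxypropyl)-2,3,4,7-tetrahydrooxepine-2-carboxylate F3, and Dess–Martin periodinane (NaHCO3, CH2Cl2) then returns to the route at aldehyde 16.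

Step 6. Facial discrimination may erode or the addition may stall, because the homoallenyl chain of 7 and the ortho-alkoxy enolsilane 11 are bulkier than the pyruvate and acetophenone partners for which the catalyst is established; partial loss of the ortho MOM group during acidic desilylation is a further possibility. The fallback sets out from 9 and 7 and replaces catalytic induction by resolution. Ketone 9 is deprotonated with LiN(iPr)2 (THF, −78 °C) to lithium enolate 10, α-ketoester 7 is added and the mixture is quenched with AcOH at −78 °C before retro-aldol equilibration. This should give racemic tert-butyl 2-{2-[2,5-bis(methoxymethoxy)phenyl]-2-oxoethyl}-2-hydroxyhepta-5,6-dienoate F4. Preparative chromatography on a chiral stationary phase (amylose tris(3,5-dimethylphenylcarbamate)) then separates the enantiomers, and the (S)-enantiomer rejoins the route as 13.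

Step 9. Protic acidolysis may cause alkylation of the liberated hydroquinone by tert-butyl or methoxymethyl cations, acid-induced β-elimination of the ring oxygen from the β-alkoxy ketone, or incomplete ester cleavage. The fallback sets out from 18, reverses the order of the last two operations and removes the groups by silyl transfer without protic acid. Reduction of 18 with NaBH4 (MeOH/CH2Cl2, −78 °C) should give tert-butyl (2S)-2-{2-[2,5-bis(methoxymethoxy)phenyl]-2-oxoethyl}-6-[(3E)-5-hydroxy-4-methylpent-3-en-1-yl]-2,3,4,7-tetrahydrooxepine-2-carboxylate F5. Me3SiOTf with 2,2′-bipyridyl (CH2Cl2, 0 °C → rt) should convert both aryl MOM ethers into aryl silyl ethers and the tert-butyl ester into the silyl ester, and should mask the allylic alcohol as its silyl ether in passing, giving the tetrakis(trimethylsilyl) derivative F6. Mild aqueous methanolysis (MeOH/H2O, pH about 5) of F6 comes back to the route at target 20.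

Further compounds
F1 | step 7 | tert-butyl (2S)-2-{2-[2,5-bis(methoxymethoxy)phenyl]-2-oxoethyl}-6-(prop-2-en-1-yl)-2,3,4,7-tetrahydrooxepine-2-carboxylate | C=CCC1=CCC[C@](CC(=O)c2cc(OCOC)ccc2OCOC)(C(=O)OC(C)(C)C)OC1
F2 | step 7 | tert-butyl (2S)-2-{2-[2,5-bis(methoxymethoxy)phenyl]-2-oxoethyl}-6-[3-(9-borabicyclo[3.3.1]nonan-9-yl)propyl]-2,3,4,7-tetrahydrooxepine-2-carboxylate | C(CCC1=CCC[C@](CC(=O)c2cc(OCOC)ccc2OCOC)(C(=O)OC(C)(C)C)OC1)B1C2CCCC1CCC2
F3 | step 7 | tert-butyl (2S)-2-{2-[2,5-bis(methoxymethoxy)phenyl]-2-oxoethyl}-6-(3-hydroxypropyl)-2,3,4,7-tetrahydrooxepine-2-carboxylate | OCCCC1=CCC[C@](CC(=O)c2cc(OCOC)ccc2OCOC)(C(=O)OC(C)(C)C)OC1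
F4 | step 6 | racemic tert-butyl 2-{2-[2,5-bis(methoxymethoxy)phenyl]-2-oxoethyl}-2-hydroxyhepta-5,6-dienoate | C=C=CCCC(O)(CC(=O)c1cc(OCOC)ccc1OCOC)C(=O)OC(C)(C)C
F5 | step 9 | tert-butyl (2S)-2-{2-[2,5-bis(methoxymethoxy)phenyl]-2-oxoethyl}-6-[(3E)-5-hydroxy-4-methylpent-3-en-1-yl]-2,3,4,7-tetrahydrooxepine-2-carboxylate | C/C(=C\CCC1=CCC[C@](CC(=O)c2cc(OCOC)ccc2OCOC)(C(=O)OC(C)(C)C)OC1)CO
F6 | step 9 | trimethylsilyl (2S)-2-{2-[2,5-bis(trimethylsilyloxy)phenyl]-2-oxoethyl}-6-[(3E)-4-methyl-5-(trimethylsilyloxy)pent-3-en-1-yl]-2,3,4,7-tetrahydrooxepine-2-carboxylate | C/C(=C\CCC1=CCC[C@](CC(=O)c2cc(O[Si](C)(C)C)ccc2O[Si](C)(C)C)(C(=O)O[Si](C)(C)C)OC1)CO[Si](C)(C)C
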